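**Plan**
Retrosynthesis: the primary allylic bromide goes back to the chloride 9 by halide exchange. Then the ring bonds C4–C5 (CHCl–CH2) and C1–C2 (CMe2–CHCl) are cut together, which splits the cyclohexane into two isoprene-sized C5 halves.
Enabling feature: C6 (CHBr) lies between C5H2 and C1Me2. This is a prenyl unit with bromine on its middle carbon, a 1,3-dielectrophile whose tertiary end is switched on through a bromiranium ion. The sp2 carbon C3 lies between the two CHCl carbons C2 and C4 and carries the two-carbon side chain, a constitutionally symmetric 1,3-dichloro-2-vinylallyl 1,3-dinucleophile.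
Forward: prenol gives electrophile 3 in two steps and 1,3-dichloroacetone gives pronucleophile 6 in two steps. In one flask the chain is joined first at CH2 (SN2), then the only ring closes at the quaternary carbon (cationic). This copies the presumed bromonium cyclisation of a halogenated myrcene and also delivers the exocyclic E alkene and the allylic halide.
Stereochemistry: C6 comes from a catalytic enantioselective bromochlorination of prenol. C2, C4 and the alkene geometry follow from it in the chair transition state of the ring closure (anti opening of the bromiranium ion, Z chlorovinyl group, A(1,3) strain, s-trans diene).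

Key step: step 5

Assumption: the (S)-configured Schiff-base ligand of step 1 is taken to give (S)-2; if the sense of induction is the opposite, its enantiomer is used.

Step 1
Reactants: 1 prenol (3-methylbut-2-en-1-ol)
Product: 2 (S)-2-bromo-3-chloro-3-methylbutan-1-ol
Conditions: NBS, ClTi(OiPr)3, 2,4-di-tert-butyl-6-[{[(2S)-1-hydroxy-3,3-dimethyl-1,1-diphenylbutan-2-yl]imino}methyl]phenol (20 mol%), hexane, −20 °C
Reagents that add atoms: N-bromosuccinimide O=C1CCC(=O)N1Br; chlorotitanium triisopropoxide CC(C)O[Ti](Cl)(OC(C)C)OC(C)C
Why: Catalytic enantioselective bromochlorination of an allylic alcohol, in which the substrate binds as alkoxide to the chiral tetravalent titanium Schiff-base complex, NBS delivers Br+ to one alkene face and titanium-bound chloride opens the bromiranium ion anti at the tertiary carbon (Markovnikov), so the single stereocentre is set by catalyst control.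

Step 2
Reactants: 2 (S)-2-bromo-3-chloro-3-methylbutan-1-ol
Product: 3 (S)-2-bromo-3-chloro-3-methylbutyl trifluoromethanesulfonate
Conditions: Tf2O, 2,6-lutidine, CH2Cl2, −78 °C; cold aqueous wash, used at once
Reagents that add atoms: trifluoromethanesulfonic anhydride O=S(=O)(OS(=O)(=O)C(F)(F)F)C(F)(F)F
Why: O-Sulfonylation (triflation) of a primary alcohol with a hindered pyridine base, which does not touch the stereocentre and gives a β-bromo triflate whose ionisation is slowed by the electron-withdrawing halogens.

Step 3
Reactants: 4 1,3-dichloroacetone
Product: 5 1-chloro-2-(chloromethyl)but-3-en-2-ol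
Conditions: CH2=CHMgBr, THF, −78 °C; aq NH4Cl at −78 °C
Reagents that add atoms: vinylmagnesium bromide C=C[Mg]Br
Why: Grignard 1,2-addition to an α,α′-dichloroketone, quenched cold so that the chlorohydrin alkoxide does not close to an epoxide, and no stereocentre arises because the two CH2Cl arms are identical.

Step 4
Reactants: 5 1-chloro-2-(chloromethyl)but-3-en-2-ol
Product: 6 1-chloro-2-(chloromethyl)buta-1,3-diene (E/Z mixture)
Conditions: methyl N-(triethylammoniosulfonyl)carbamate (Burgess reagent), toluene, 50 °C, BHT; used cold and soon
Reagents that add atoms: none
Why: Burgess dehydration (syn elimination of the sulfamate ester) of a tertiary alcohol whose only β-hydrogens sit on the acidified CH2Cl arms, so one constitution can form, and the E/Z ratio does not matter because the geometry is erased on deprotonation in step 5.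

Step 5
Reactants: 6 1-chloro-2-(chloromethyl)buta-1,3-diene; 3 (S)-2-bromo-3-chloro-3-methylbutyl trifluoromethanesulfonate
Product: 9 (2S,3E,4S,6S)-6-bromo-2,4-dichloro-3-(2-chloroethylidene)-1,1-dimethylcyclohexane, via dichlorovinylallyllithium 7 (not isolated), via open-chain bromotrichloride 8 (not isolated)
Conditions: 6, LiN(iPr)2, THF, −95 °C; CuCl·2LiCl (10 mol%), then 3, −95 to −40 °C; volatiles off at 0 °C; (CF3)2CHOH, 0.01 M, 0 to 25 °C
Reagents that add atoms: none
Why: Proposed new method: LiN(iPr)2 removes an allylic CH2Cl proton of 6 to give the 1,3-dichloro-2-vinylallyl anion 7, which with copper assistance displaces the primary triflate of 3 by SN2 and makes the C4–C5 bond in 8, and after the switch to the ionising, non-nucleophilic (CF3)2CHOH the tertiary chloride leaves with anchimeric help from bromine, the chlorovinyl terminus of the diene opens the enantiopure bromiranium ion at CMe2 to make the C1–C2 bond, and the allyl cation takes the chloride back at its primary end, so that 8 and 9 are isomers. The closest known reaction types are the copper-catalysed coupling of primary alkyl triflates with allylic organometallics and the enantiospecific solvolytic bromonium–olefin cyclisation of β-bromo tertiary chlorides; new are the chlorinated allyl nucleophile, the 1-chlorodiene as terminator and the telescoping, and the second half copies the presumed bromonium cyclisation of a halogenated myrcene. The six-membered ring closes 6-endo with respect to both the attacking C=C bond and the bromiranium ion, through a chair. C6 (CHBr) keeps the configuration of 3 because bromine never leaves this carbon, and anti opening of the bromiranium ion makes Br equatorial; C2 is controlled by the Z chlorovinyl geometry, whose chlorine, cis to the chain, becomes axial and thus trans to Br. C4 arises without bias in the alkylation, but as a secondary allylic chloride it should epimerise in this medium by ionisation and return through the planar 1,3-dichloroallyl cation and its gem-dichloride isomer (LiOTf and CuCl left in the flask help, and the same process interconverts E and Z chlorovinyl forms), so that under Curtin–Hammett conditions the material drains through the one chair with Br equatorial and both chlorines axial, the equatorial C4–Cl alternative being penalised by A(1,3) strain with the s-trans vinyl group, which in turn places CH2Cl cis to C4 (E alkene). The step needs site selectivity between the two electrophilic carbons (secured by the SN2-then-SN1 order, tertiary chloride and neopentyl-type bromide being inert to SN2), indifference to which allyl terminus reacts (secured by the equivalence of the two CHCl termini of 7, the cross-conjugated vinyl group carrying no charge) and six- over seven-ring closure (secured by attack through the diene terminus that leaves an allyl cation).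

Step 6
Reactants: 9 (2S,3E,4S,6S)-6-bromo-2,4-dichloro-3-(2-chloroethylidene)-1,1-dimethylcyclohexane
Product: 10 (2S,3E,4S,6S)-6-bromo-3-(2-bromoethylidene)-2,4-dichloro-1,1-dimethylcyclohexane
Conditions: NaBr (1.1 equiv), acetone, 0 °C to rt
Reagents that add atoms: sodium bromide [Na+].[Br-]
Why: Finkelstein halide exchange (SN2) driven by precipitation of NaCl, which should touch only the unhindered primary allylic chloride because C2–Cl and C6–Br are neopentyl-type and exchange at the axial C4–Cl would give an A(1,3)-strained equatorial bromide, so no stereocentre is affected.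

**Compound list**
1 | prenol (3-methylbut-2-en-1-ol) | CC(C)=CCO | starting material
2 | (S)-2-bromo-3-chloro-3-methylbutan-1-ol | CC(C)(Cl)[C@@H](Br)CO | intermediate
3 | (S)-2-bromo-3-chloro-3-methylbutyl trifluoromethanesulfonate | CC(C)(Cl)[C@@H](Br)COS(=O)(=O)C(F)(F)F | intermediate
4 | 1,3-dichloroacetone | ClCC(=O)CCl | starting material
5 | 1-chloro-2-(chloromethyl)but-3-en-2-ol | OC(CCl)(CCl)C=C | intermediate
6 | 1-chloro-2-(chloromethyl)buta-1,3-diene (E/Z mixture) | ClCC(C=C)=CCl | intermediate
7 | (1,3-dichloro-2-vinylallyl)lithium | [Li]C(Cl)C(C=C)=CCl | intermediate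
8 | (3Z,4S,6S)-6-bromo-4,7-dichloro-3-(chloromethylidene)-7-methyloct-1-ene | CC(C)(Cl)[C@@H](Br)C[C@H](Cl)/C(C=C)=C\Cl | intermediate
9 | (2S,3E,4S,6S)-6-bromo-2,4-dichloro-3-(2-chloroethylidene)-1,1-dimethylcyclohexane | CC1(C)[C@@H](Br)C[C@H](Cl)/C(=C\CCl)[C@@H]1Cl | intermediate
10 | (2S,3E,4S,6S)-6-bromo-3-(2-bromoethylidene)-2,4-dichloro-1,1-dimethylcyclohexane | CC1(C)[C@@H](Br)C[C@H](Cl)/C(=C\CBr)[C@@H]1Cl | target

Total steps: 6. Longest linear sequence: 4 steps (1 → 2 → 3 → 9 → 10, or 4 → 5 → 6 → 9 → 10).

**Steps most likely to fail**

1. Step 5.
What may go wrong:
- The basic carbenoid-type anion may cause elimination or bromine-philic attack on the triflate instead of substitution.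
- Epimerisation at C4 may be too slow compared with ring closure, which would give poor diastereoselectivity at C4 and erode the alkene geometry.
- Solvent capture may outrun the weakly nucleophilic chlorodiene.

Fallback: it sets out from 3 and comes back at 8, which is then isolated as a single isomer and cyclised on its own in (CF3)2CHOH to 9. The chlorinated centre is set by catalyst control and the C3–C4 bond is made by carbonyl chemistry.
- Copper-catalysed coupling of 3 with allylmagnesium bromide (Li2CuCl4 5 mol%, THF, −78 °C) should give (S)-5-bromo-6-chloro-6-methylhept-1-ene F1.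
- Ozonolysis (O3, then PPh3) gives (S)-4-bromo-5-chloro-5-methylhexanal F2.
- Enamine-catalysed α-chlorination (NCS, the fitting enantiomer of 2,5-diphenylpyrrolidine) gives (2S,4S)-4-bromo-2,5-dichloro-5-methylhexanal F3.
- Addition of vinylmagnesium bromide at −78 °C gives (4S,6S)-6-bromo-4,7-dichloro-7-methyloct-1-en-3-ol F4 as carbinol epimers.
- Dess–Martin oxidation gives (4S,6S)-6-bromo-4,7-dichloro-7-methyloct-1-en-3-one F5.
- Wittig chloromethylenation (Ph3P=CHCl, −78 °C), followed by separation of the alkene isomers, gives 8.

2. Step 6.
What may go wrong: halide scrambling, that is, bromide may also enter at the secondary allylic position C4 or cause allylic transposition while NaCl precipitates.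

Fallback: it sets out from 9 and comes back at 10, passing through oxygen instead of direct halide exchange.
- CsOAc in DMF at 0 °C should displace only the primary allylic chloride, giving 2-[(E,2S,4S,6S)-4-bromo-2,6-dichloro-3,3-dimethylcyclohexylidene]ethyl acetate F6.
- iBu2AlH in CH2Cl2 at −78 °C frees 2-[(E,2S,4S,6S)-4-bromo-2,6-dichloro-3,3-dimethylcyclohexylidene]ethanol F7.
- Appel bromination (CBr4, PPh3, CH2Cl2, 0 °C) gives 10 with no free halide ion in solution.

3. Step 4.
What may go wrong: the allylic sulfamate may ionise and rearrange instead of undergoing syn elimination, and the chlorodiene may polymerise on isolation.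

Fallback: it sets out from 5 and comes back at 6, using transposition and then 1,4-elimination.
- SOCl2 in Et2O at 0 °C should convert 5 with allylic transposition into 1,4-dichloro-2-(chloromethyl)but-2-ene F8, which is storable.
- 1,4-Dehydrochlorination with DBU in Et2O just before use gives 6 as a solution that goes straight into step 5.

**Further compounds**
F1 | step 5 | (S)-5-bromo-6-chloro-6-methylhept-1-ene | CC(C)(Cl)[C@@H](Br)CCC=C
F2 | step 5 | (S)-4-bromo-5-chloro-5-methylhexanal | CC(C)(Cl)[C@@H](Br)CCC=O
F3 | step 5 | (2S,4S)-4-bromo-2,5-dichloro-5-methylhexanal | CC(C)(Cl)[C@@H](Br)C[C@H](Cl)C=O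
F4 | step 5 | (4S,6S)-6-bromo-4,7-dichloro-7-methyloct-1-en-3-ol (carbinol epimers) | CC(C)(Cl)[C@@H](Br)C[C@H](Cl)C(O)C=C
F5 | step 5 | (4S,6S)-6-bromo-4,7-dichloro-7-methyloct-1-en-3-one | CC(C)(Cl)[C@@H](Br)C[C@H](Cl)C(=O)C=C
F6 | step 6 | 2-[(E,2S,4S,6S)-4-bromo-2,6-dichloro-3,3-dimethylcyclohexylidene]ethyl acetate | CC1(C)[C@@H](Br)C[C@H](Cl)/C(=C\COC(C)=O)[C@@H]1Cl
F7 | step 6 | 2-[(E,2S,4S,6S)-4-bromo-2,6-dichloro-3,3-dimethylcyclohexylidene]ethanol | CC1(C)[C@@H](Br)C[C@H](Cl)/C(=C\CO)[C@@H]1Cl
F8 | step 4 | 1,4-dichloro-2-(chloromethyl)but-2-ene | ClCC=C(CCl)CCl
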